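## The problem

1. The target is a sesquineolignan: a 7-hydroxy-dibenzylbutyrolactone whose central ring B is tied through its phenol oxygen O4 to C8'' of a guaiacylglycerol unit (numbering: ring A on C7'; lactone C8', C9'(=O), O, C9H2, C8; carbinol C7 on C1 of ring B; ether carbon C8'', C9''H2OH and carbinol C7'' on ring C).
2. The carbon chains are simple; the difficulty is five stereocentres in two clusters, C7/C8/C8' (all R: trans lactone, C7–OH anti to the C8–C8' bond in the aldol sense) and C7''/C8'' (S,S, threo), which sit on opposite sides of the para-substituted ring B and cannot control each other.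
3. Within the lactone cluster C8 can control C8' (trans alkylation of the lactone enolate), but the exocyclic carbinol C7 is only weakly controlled from C8 if it is made by ketone reduction, so it is best set in the same event as C8.
4. C8'' is a secondary ether carbon between a benzylic carbinol and a CH2OH; making its C–O bond by substitution invites elimination, neighbouring-group participation and loss of configuration.
5. Both benzylic carbinols ionise in acid (the C7 cation is trapped by ring A, the C7'' cation scrambles threo and erythro), the para-hydroxybenzyl alcohol of ring C gives a quinone methide in base, the lactone opens or migrates to O7 in base, and the benzylic C–O bonds are at risk under hydrogenolysis.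
6. The feature that opens the structure is the triad C7(OH)–C8–C9H2–O at the lactone ring, with C7 on C1 of ring B: C9 is an acyl carbon in reduced form, so C7–C8 is an aldol bond between a ring B aldehyde and the C8 enolate of a succinate (C9–C8–C8'–C9'), and the reduced C9 closes the lactone onto C9' by itself.
7. The same triad returns as C7''(OH)–C8''(OAr)–C9''H2OH on ring C, where the enolate carbon C8'' already carries O4 of ring B; ring B, a 4-oxygenated benzaldehyde, is thus aldol acceptor for one triad and enolate substituent for the other.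

## Retrosynthesis

**29 to 28.** Only Si–O bonds are cut. All five hydroxyls of 29 are carried as silyl ethers (two aryl triisopropylsilyl, three alkyl tert-butyldimethylsilyl) in 28, so the last step needs buffered fluoride only, with no acid, strong base or hydrogenolysis near the benzylic carbinols.

**28 to 24 and 26.** The C8'–C7' bond is cut. Against the neighbouring C8–C8' cut (conjugate addition to a butenolide), this removes ring A and the C8' centre in one move and leaves a lactone 24 whose single ring substituent directs the incoming benzyl bromide 26 to the opposite face. The forward reaction must only be trans-selective, which is the thermodynamic sense as well.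

**24 to 23 to 20.** The lactone acyl–oxygen bond (O–C9') is opened and C9 is raised to the acyl level carrying an oxazolidinone. In the forward sense one hydride reagent must cleave the imide of 20 to the C9 alcohol 22 without touching the methyl ester; the primary alcohol then closes the lactone 23, and silylation of O7 gives 24. The auxiliary removal and the ring closure are the same operation.

**20 to 14 and 17 (key disconnection).** The C7–C8 bond is cut as an anti-aldol. The neighbouring cuts are weaker: C7–C1 of ring B (aryl-metal addition to a lactone aldehyde) would rely on Felkin control, and C8–C8' needs an acyl-anion equivalent and a later ketone reduction. The chosen cut sets C7 and C8 together under auxiliary control and joins the whole ring B/ring C half (aldehyde 14, two stereocentres) to a one-step succinate imide 17. The forward reaction must be anti-selective, must enolise only the imide CH2, and must override any influence of the remote C7''/C8'' centres.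

**14 to 11 to 10 to 8.** Functional-group changes only: the aldehyde comes from the aryl bromide of 11 (bromine–lithium exchange, DMF), the two silyl ethers from diol 10, and C9''H2OH from reductive removal of the auxiliary in 8. The bromine is a formyl group that survives the boron aldol and the borohydride.

**8 to 3 and 5.** The C7''–C8'' bond is cut as a syn-aldol of the aryloxyacetyl imide 3 with aldehyde 5. The alternative cut at O4–C8'' would make the ether by substitution at a stereocentre. Here the O4–C8'' bond exists before C8'' becomes stereogenic, and the threo pair is set in one step by the same (R)-auxiliary that later serves the key step.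

**3 to 1 and 2; 5 to 4; 17 to 15 and 16; 26 to 25 to 5.** Phenol alkylation of 1 with the chloroacetyl imide 2; silylation of vanillin 4; N-acylation of oxazolidinone 15 with the succinate half-ester chloride 16; reduction and bromination of 5 via alcohol 25.

## Roads not taken

**Alternative 1: late ether formation at O4–C8'' (the obvious route).**
- Cut: the O4–C8'' ether bond, after a separate synthesis of the lignan phenol A1.
- Forward key step: alkylation of A1 with bromoketone A2 to aryloxy ketone A3, then hydroxymethylation at C8'' and ketone reduction.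
- Why the chosen plan is better: C8'' is created on an enolisable ketone far from any stereocentre, and the reduction gives erythro/threo mixtures, so the (7''S,8''S) isomer is one of four. The hydroxymethylation needs base in the presence of the lactone. The stereocontrolled variant (displacement of a sulfonate or Mitsunobu reaction of A1 on an arylglycerol) must invert a secondary carbon flanked by a benzylic oxygen and needs the erythro precursor. A1 still needs its own three-centre synthesis and a selectively freed phenol. The chosen plan never substitutes at C8'' and never needs the lignan as a free phenol.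

**Alternative 2: reversed polarity at C7 (acyl-anion conjugate addition).**
- Cut: C7–C8 with C7 as nucleophile.
- Forward key step: the dithiane A4 of aldehyde 14 is lithiated, added to a chiral 5-alkoxybutenolide and trapped with bromide 26; removal of the alkoxy group and the dithiane gives ketone A5, which is reduced.
- Why the chosen plan is better: this sets C8 and C8' but leaves C7 to a late hydride reduction next to an epimerisable, beta-acyloxy ketone carbon (C8 of A5 can eliminate the lactone oxygen). It needs a stoichiometric chiral butenolide that must be excised, and a dithiane cleavage beside three electron-rich arenes. It is about four steps longer after fragment union, and the C7 configuration is the least certain point. The aldol makes C7 and C8 in the bond-forming step.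

**Alternative 3: C8–C8' by Ireland–Claisen rearrangement.**
- Cut: the C8–C8' bond.
- Forward key step: [3,3] rearrangement of the allylic ester A6 (C7 set beforehand by enantioselective ketone reduction) to acid A7, then oxidative cleavage of the vinyl group to C9, reduction and lactonisation.
- Why the chosen plan is better: relay from the C7 silyloxy centre to C8/C8' depends on enolate geometry and on allylic 1,2-induction through a chair, which is not secure for an aryl/silyloxy-substituted stereocentre. The vinyl-to-CH2OH change needs an oxidant beside three electron-rich rings. The run-up (ynone, reduction, alkene geometry, esterification) is longer than one aldol.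

Key step: step 8

## Route

Remarks. Compound 2 is taken as purchased. ArB in names stands for 4-{[(1S,2S)-1,3-bis(tert-butyldimethylsilyloxy)-1-[3-methoxy-4-(triisopropylsilyloxy)phenyl]propan-2-yl]oxy}-3-methoxyphenyl (ring B carrying the protected ring C unit on O4). Descriptor changes at C8'' (8 to 10) and at C8 (21 to 22) come only from the CIP rank of C9''/C9 falling on reduction; no centre is inverted.

Step 1
Reactants: 1 4-bromo-2-methoxyphenol; 2 (R)-4-benzyl-3-(chloroacetyl)oxazolidin-2-one
Product: 3 (R)-4-benzyl-3-[(4-bromo-2-methoxyphenoxy)acetyl]oxazolidin-2-one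
Conditions: K2CO3, NaI (10 mol%), acetone, 45 °C
Reagents that add atoms: none
Why: Williamson etherification; the phenoxide displaces halide alpha to the imide carbonyl (Finkelstein activation by iodide), and K2CO3 is too weak to enolise or cleave the imide. The O4–C8'' bond is made at an achiral CH2, before C8'' becomes a stereocentre.

Step 2
Reactants: 4 vanillin (4-hydroxy-3-methoxybenzaldehyde)
Product: 5 3-methoxy-4-(triisopropylsilyloxy)benzaldehyde
Conditions: i-Pr3SiCl, imidazole, DMF, rt
Reagents that add atoms: triisopropylsilyl chloride, CC(C)[Si](Cl)(C(C)C)C(C)C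
Why: Standard phenol silylation; the triisopropylsilyl ether survives borohydride, organolithium and amide bases and leaves with fluoride at the end.

Step 3
Reactants: 3 (R)-4-benzyl-3-[(4-bromo-2-methoxyphenoxy)acetyl]oxazolidin-2-one; 5 3-methoxy-4-(triisopropylsilyloxy)benzaldehyde
Product: 8 (R)-4-benzyl-3-{(2R,3S)-2-(4-bromo-2-methoxyphenoxy)-3-hydroxy-3-[3-methoxy-4-(triisopropylsilyloxy)phenyl]propanoyl}oxazolidin-2-one, via dibutylboron (Z)-enolate 6 (not isolated), via dibutylboron aldolate 7 (not isolated)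
Conditions: Bu2BOTf, i-Pr2NEt, CH2Cl2, −78 to 0 °C; 5, −78 to 0 °C; pH 7 buffer, MeOH, H2O2
Reagents that add atoms: none
Why: Evans syn-aldol of a glycolate imide: soft enolisation gives the (Z)-boron enolate 6, which adds to 5 through a closed chair with the auxiliary carbonyl turned away from boron. The benzyl group of the (R)-auxiliary fixes the enolate face (C8'') and the chair places C7''–O syn to O4, i.e. the threo (7''S,8''S) pair.

Step 4
Reactants: 8 (R)-4-benzyl-3-{(2R,3S)-2-(4-bromo-2-methoxyphenoxy)-3-hydroxy-3-[3-methoxy-4-(triisopropylsilyloxy)phenyl]propanoyl}oxazolidin-2-one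
Product: 10 (1S,2S)-2-(4-bromo-2-methoxyphenoxy)-1-[3-methoxy-4-(triisopropylsilyloxy)phenyl]propane-1,3-diol, via hydroxy aldehyde 9 (not isolated)
Conditions: LiBH4, H2O (1 equiv), THF, 0 °C
Reagents that add atoms: none
Why: Reductive cleavage of the N-acyloxazolidinone: hydride attacks the exocyclic imide carbonyl, the auxiliary leaves, and aldehyde 9 is reduced as it forms, so C8'' is not exposed to epimerisation. The aryl bromide and the silyl ether are inert.

Step 5
Reactants: 10 (1S,2S)-2-(4-bromo-2-methoxyphenoxy)-1-[3-methoxy-4-(triisopropylsilyloxy)phenyl]propane-1,3-diol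
Product: 11 1,3-bis(tert-butyldimethylsilyl) ether of 10
Conditions: t-BuMe2SiOTf, 2,6-lutidine, CH2Cl2, −40 to 0 °C
Reagents that add atoms: tert-butyldimethylsilyl triflate, CC(C)(C)[Si](C)(C)OS(=O)(=O)C(F)(F)F
Why: The silyl triflate silylates both the primary and the hindered benzylic hydroxyl; the diol protection carries no acetal and leaves with the other silyl groups in one fluoride step.

Step 6
Reactants: 11 1,3-bis(tert-butyldimethylsilyl) ether of 10
Product: 14 4-{[(1S,2S)-1,3-bis(tert-butyldimethylsilyloxy)-1-[3-methoxy-4-(triisopropylsilyloxy)phenyl]propan-2-yl]oxy}-3-methoxybenzaldehyde, via aryllithium 12 (not isolated), via lithium aminoalkoxide 13 (not isolated)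
Conditions: n-BuLi, THF, −78 °C; DMF, −78 to 0 °C; H2O
Reagents that add atoms: N,N-dimethylformamide, CN(C)C=O
Why: Bromine–lithium exchange at −78 °C outruns any deprotonation; aryllithium 12 adds to DMF to give the stable tetrahedral alkoxide 13, which releases the aldehyde only on aqueous work-up (Bouveault formylation).

Step 7
Reactants: 15 (R)-4-benzyloxazolidin-2-one; 16 methyl 4-chloro-4-oxobutanoate
Product: 17 methyl 4-[(R)-4-benzyl-2-oxooxazolidin-3-yl]-4-oxobutanoate
Conditions: Et3N, DMAP (10 mol%), CH2Cl2, 0 °C to rt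
Reagents that add atoms: none
Why: N-acylation of the oxazolidinone by the acid chloride under acyl-transfer catalysis; the methyl ester end is untouched.

Step 8
Reactants: 14 4-{[(1S,2S)-1,3-bis(tert-butyldimethylsilyloxy)-1-[3-methoxy-4-(triisopropylsilyloxy)phenyl]propan-2-yl]oxy}-3-methoxybenzaldehyde; 17 methyl 4-[(R)-4-benzyl-2-oxooxazolidin-3-yl]-4-oxobutanoate
Product: 20 methyl (3S,4R)-3-[(R)-4-benzyl-2-oxooxazolidine-3-carbonyl]-4-hydroxy-4-ArB-butanoate, via chloromagnesium (Z)-enolate 18 (not isolated), via trimethylsilyl ether 19 (not isolated)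
Conditions: MgCl2 (20 mol%), Et3N, Me3SiCl, EtOAc, 23 °C; then PPTS (cat.), MeOH, 0 °C
Reagents that add atoms: none
Why: MgCl2 binds both imide carbonyls of 17 and Et3N removes a C8 proton to give the chelated (Z)-enolate 18, which adds reversibly to 14; Me3SiCl silylates the magnesium aldolate, which makes the addition irreversible and returns the magnesium halide, and silyl ether 19 is methanolysed on work-up. The closest known reaction type is the magnesium halide-catalysed anti-aldol reaction of N-acyloxazolidinones with non-enolisable aromatic aldehydes. The step closes no ring; it joins C7 to C8. C8 is set by the benzyl group of the (R)-auxiliary, which shields one face of the chelated enolate so that the aldehyde enters on the face that alkylations of such enolates use. C7 is set relative to C8 by the boat-like chelate transition state of the (Z)-enolate, which gives the anti adduct (7R,8S in target numbering). The step needs enolisation of the imide CH2 only (the ester CH2 is not acidified by chelation), an acceptor without alpha hydrogens (14 has none), and reagent control over the C7''/C8'' centres, which lie across ring B and should not bias the addition. Silylation in the flask should also keep O7 from closing onto the methyl ester.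

Step 9
Reactants: 20 methyl (3S,4R)-3-[(R)-4-benzyl-2-oxooxazolidine-3-carbonyl]-4-hydroxy-4-ArB-butanoate
Product: 23 (R)-4-[(R)-ArB(hydroxy)methyl]dihydrofuran-2(3H)-one, via formyl ester 21 (not isolated), via hydroxy ester 22 (not isolated)
Conditions: NaBH4, THF/H2O (4:1), 0 °C to rt
Reagents that add atoms: none
Why: Reductive auxiliary cleavage with NaBH4 in wet THF, which reduces imides much faster than methyl esters; aldehyde 21 is reduced as it forms, so C8 keeps its configuration. The primary C9 hydroxyl of 22 closes the five-membered lactone onto the ester (5-exo-trig acyl substitution) faster than the hindered benzylic C7 hydroxyl.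

Step 10
Reactants: 23 (R)-4-[(R)-ArB(hydroxy)methyl]dihydrofuran-2(3H)-one
Product: 24 (R)-4-[(R)-ArB(tert-butyldimethylsilyloxy)methyl]dihydrofuran-2(3H)-one
Conditions: t-BuMe2SiOTf, 2,6-lutidine, CH2Cl2, −78 to −20 °C
Reagents that add atoms: tert-butyldimethylsilyl triflate, CC(C)(C)[Si](C)(C)OS(=O)(=O)C(F)(F)F
Why: Silylation of the secondary benzylic hydroxyl; it blocks alkoxide-driven lactone migration to O7 and O-alkylation in step 13.

Step 11
Reactants: 5 3-methoxy-4-(triisopropylsilyloxy)benzaldehyde
Product: 25 [3-methoxy-4-(triisopropylsilyloxy)phenyl]methanol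
Conditions: NaBH4, MeOH, 0 °C
Reagents that add atoms: none
Why: Borohydride reduction of an aromatic aldehyde; the aryl silyl ether is stable under these conditions.

Step 12
Reactants: 25 [3-methoxy-4-(triisopropylsilyloxy)phenyl]methanol
Product: 26 4-(bromomethyl)-2-methoxy-1-(triisopropylsilyloxy)benzene
Conditions: PBr3, Et2O, 0 °C
Reagents that add atoms: phosphorus tribromide, BrP(Br)Br
Why: Bromide displaces the activated phosphite ester of a primary benzylic alcohol; the bromide is used at once because para-silyloxybenzyl bromides ionise on storage.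

Step 13
Reactants: 24 (R)-4-[(R)-ArB(tert-butyldimethylsilyloxy)methyl]dihydrofuran-2(3H)-one; 26 4-(bromomethyl)-2-methoxy-1-(triisopropylsilyloxy)benzene
Product: 28 (3R,4R)-4-[(R)-ArB(tert-butyldimethylsilyloxy)methyl]-3-[3-methoxy-4-(triisopropylsilyloxy)benzyl]dihydrofuran-2(3H)-one, via lithium enolate 27 (not isolated)
Conditions: LiN(SiMe3)2, THF, −78 °C; 26, DMPU, −78 to −40 °C
Reagents that add atoms: none
Why: Alkylation of a beta-substituted gamma-butyrolactone enolate: 26 attacks enolate 27 on the face opposite the large C8 substituent, which sets C8' as the 8,8'-trans (8'R) isomer. This is the standard entry to dibenzylbutyrolactone lignans and also the thermodynamic sense.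

Step 14
Reactants: 28 (3R,4R)-4-[(R)-ArB(tert-butyldimethylsilyloxy)methyl]-3-[3-methoxy-4-(triisopropylsilyloxy)benzyl]dihydrofuran-2(3H)-one
Product: 29 (3R,4R)-4-[(R)-{4-[(1S,2S)-1,3-dihydroxy-1-(4-hydroxy-3-methoxyphenyl)propan-2-yl]oxy-3-methoxyphenyl}(hydroxy)methyl]-3-(4-hydroxy-3-methoxybenzyl)dihydrofuran-2(3H)-one (CNP0233652.1)
Conditions: Bu4NF, AcOH (1:1), THF, 0 °C to rt
Reagents that add atoms: none
Why: Fluoride cleaves all five Si–O bonds (two aryl, three alkyl); acetic acid buffers the phenoxides and alkoxides so that the lactone, C8' and the para-hydroxybenzylic carbinol at C7'' are not exposed to strong base. No acid or hydrogenolysis touches the benzylic C–O bonds.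

## Compound list

1 | 4-bromo-2-methoxyphenol | COc1cc(Br)ccc1O | starting material
2 | (R)-4-benzyl-3-(chloroacetyl)oxazolidin-2-one | ClCC(=O)N1[C@H](Cc2ccccc2)COC1=O | starting material
3 | (R)-4-benzyl-3-[(4-bromo-2-methoxyphenoxy)acetyl]oxazolidin-2-one | COc1cc(Br)ccc1OCC(=O)N1[C@H](Cc2ccccc2)COC1=O | intermediate
4 | vanillin (4-hydroxy-3-methoxybenzaldehyde) | COc1cc(C=O)ccc1O | starting material
5 | 3-methoxy-4-(triisopropylsilyloxy)benzaldehyde | COc1cc(C=O)ccc1O[Si](C(C)C)(C(C)C)C(C)C | intermediate
6 | dibutylboron (Z)-enolate of 3 (formed in the flask) | CCCCB(CCCC)O/C(=C\Oc1ccc(Br)cc1OC)N1[C@H](Cc2ccccc2)COC1=O | intermediate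
7 | dibutylboron aldolate of 8 (formed in the flask) | COc1cc(Br)ccc1O[C@@H](C(=O)N1[C@H](Cc2ccccc2)COC1=O)[C@@H](OB(CCCC)CCCC)c1ccc(O[Si](C(C)C)(C(C)C)C(C)C)c(OC)c1 | intermediate
8 | (R)-4-benzyl-3-{(2R,3S)-2-(4-bromo-2-methoxyphenoxy)-3-hydroxy-3-[3-methoxy-4-(triisopropylsilyloxy)phenyl]propanoyl}oxazolidin-2-one | COc1cc(Br)ccc1O[C@@H](C(=O)N1[C@H](Cc2ccccc2)COC1=O)[C@@H](O)c1ccc(O[Si](C(C)C)(C(C)C)C(C)C)c(OC)c1 | intermediate
9 | (2R,3S)-2-(4-bromo-2-methoxyphenoxy)-3-hydroxy-3-[3-methoxy-4-(triisopropylsilyloxy)phenyl]propanal (formed in the flask) | COc1cc(Br)ccc1O[C@@H](C=O)[C@@H](O)c1ccc(O[Si](C(C)C)(C(C)C)C(C)C)c(OC)c1 | intermediate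
10 | (1S,2S)-2-(4-bromo-2-methoxyphenoxy)-1-[3-methoxy-4-(triisopropylsilyloxy)phenyl]propane-1,3-diol | COc1cc(Br)ccc1O[C@@H](CO)[C@@H](O)c1ccc(O[Si](C(C)C)(C(C)C)C(C)C)c(OC)c1 | intermediate
11 | 1,3-bis(tert-butyldimethylsilyl) ether of 10 | COc1cc(Br)ccc1O[C@@H](CO[Si](C)(C)C(C)(C)C)[C@@H](O[Si](C)(C)C(C)(C)C)c1ccc(O[Si](C(C)C)(C(C)C)C(C)C)c(OC)c1 | intermediate
12 | aryllithium from 11, Li in place of Br (formed in the flask) | COc1cc([Li])ccc1O[C@@H](CO[Si](C)(C)C(C)(C)C)[C@@H](O[Si](C)(C)C(C)(C)C)c1ccc(O[Si](C(C)C)(C(C)C)C(C)C)c(OC)c1 | intermediate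
13 | lithium alkoxide of the dimethylamino carbinol from 12 and DMF (formed in the flask) | COc1cc(C(O[Li])N(C)C)ccc1O[C@@H](CO[Si](C)(C)C(C)(C)C)[C@@H](O[Si](C)(C)C(C)(C)C)c1ccc(O[Si](C(C)C)(C(C)C)C(C)C)c(OC)c1 | intermediate
14 | 4-{[(1S,2S)-1,3-bis(tert-butyldimethylsilyloxy)-1-[3-methoxy-4-(triisopropylsilyloxy)phenyl]propan-2-yl]oxy}-3-methoxybenzaldehyde | COc1cc(C=O)ccc1O[C@@H](CO[Si](C)(C)C(C)(C)C)[C@@H](O[Si](C)(C)C(C)(C)C)c1ccc(O[Si](C(C)C)(C(C)C)C(C)C)c(OC)c1 | intermediate
15 | (R)-4-benzyloxazolidin-2-one | O=C1OC[C@@H](Cc2ccccc2)N1 | starting material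
16 | methyl 4-chloro-4-oxobutanoate | COC(=O)CCC(Cl)=O | starting material
17 | methyl 4-[(R)-4-benzyl-2-oxooxazolidin-3-yl]-4-oxobutanoate | COC(=O)CCC(=O)N1[C@H](Cc2ccccc2)COC1=O | intermediate
18 | chloromagnesium (Z)-enolate of 17 (formed in the flask) | COC(=O)C/C=C(\O[Mg]Cl)N1[C@H](Cc2ccccc2)COC1=O | intermediate
19 | trimethylsilyl ether of 20 (formed in the flask) | COC(=O)C[C@H](C(=O)N1[C@H](Cc2ccccc2)COC1=O)[C@@H](O[Si](C)(C)C)c1ccc(O[C@@H](CO[Si](C)(C)C(C)(C)C)[C@@H](O[Si](C)(C)C(C)(C)C)c2ccc(O[Si](C(C)C)(C(C)C)C(C)C)c(OC)c2)c(OC)c1 | intermediate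
20 | methyl (3S,4R)-3-[(R)-4-benzyl-2-oxooxazolidine-3-carbonyl]-4-hydroxy-4-ArB-butanoate | COC(=O)C[C@H](C(=O)N1[C@H](Cc2ccccc2)COC1=O)[C@@H](O)c1ccc(O[C@@H](CO[Si](C)(C)C(C)(C)C)[C@@H](O[Si](C)(C)C(C)(C)C)c2ccc(O[Si](C(C)C)(C(C)C)C(C)C)c(OC)c2)c(OC)c1 | intermediate
21 | methyl (3S,4R)-3-formyl-4-hydroxy-4-ArB-butanoate (formed in the flask) | COC(=O)C[C@H](C=O)[C@@H](O)c1ccc(O[C@@H](CO[Si](C)(C)C(C)(C)C)[C@@H](O[Si](C)(C)C(C)(C)C)c2ccc(O[Si](C(C)C)(C(C)C)C(C)C)c(OC)c2)c(OC)c1 | intermediate
22 | methyl (3R,4R)-4-hydroxy-3-(hydroxymethyl)-4-ArB-butanoate (formed in the flask) | COC(=O)C[C@H](CO)[C@@H](O)c1ccc(O[C@@H](CO[Si](C)(C)C(C)(C)C)[C@@H](O[Si](C)(C)C(C)(C)C)c2ccc(O[Si](C(C)C)(C(C)C)C(C)C)c(OC)c2)c(OC)c1 | intermediate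
23 | (R)-4-[(R)-ArB(hydroxy)methyl]dihydrofuran-2(3H)-one | O=C1C[C@H](CO1)[C@@H](O)c1ccc(O[C@@H](CO[Si](C)(C)C(C)(C)C)[C@@H](O[Si](C)(C)C(C)(C)C)c2ccc(O[Si](C(C)C)(C(C)C)C(C)C)c(OC)c2)c(OC)c1 | intermediate
24 | (R)-4-[(R)-ArB(tert-butyldimethylsilyloxy)methyl]dihydrofuran-2(3H)-one | O=C1C[C@H](CO1)[C@@H](O[Si](C)(C)C(C)(C)C)c1ccc(O[C@@H](CO[Si](C)(C)C(C)(C)C)[C@@H](O[Si](C)(C)C(C)(C)C)c2ccc(O[Si](C(C)C)(C(C)C)C(C)C)c(OC)c2)c(OC)c1 | intermediate
25 | [3-methoxy-4-(triisopropylsilyloxy)phenyl]methanol | COc1cc(CO)ccc1O[Si](C(C)C)(C(C)C)C(C)C | intermediate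
26 | 4-(bromomethyl)-2-methoxy-1-(triisopropylsilyloxy)benzene | COc1cc(CBr)ccc1O[Si](C(C)C)(C(C)C)C(C)C | intermediate
27 | lithium enolate of 24 (formed in the flask) | [Li]OC1=C[C@H](CO1)[C@@H](O[Si](C)(C)C(C)(C)C)c1ccc(O[C@@H](CO[Si](C)(C)C(C)(C)C)[C@@H](O[Si](C)(C)C(C)(C)C)c2ccc(O[Si](C(C)C)(C(C)C)C(C)C)c(OC)c2)c(OC)c1 | intermediate
28 | (3R,4R)-4-[(R)-ArB(tert-butyldimethylsilyloxy)methyl]-3-[3-methoxy-4-(triisopropylsilyloxy)benzyl]dihydrofuran-2(3H)-one | COc1cc(C[C@H]2C(=O)OC[C@@H]2[C@@H](O[Si](C)(C)C(C)(C)C)c2ccc(O[C@@H](CO[Si](C)(C)C(C)(C)C)[C@@H](O[Si](C)(C)C(C)(C)C)c3ccc(O[Si](C(C)C)(C(C)C)C(C)C)c(OC)c3)c(OC)c2)ccc1O[Si](C(C)C)(C(C)C)C(C)C | intermediate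
29 | (3R,4R)-4-[(R)-{4-[(1S,2S)-1,3-dihydroxy-1-(4-hydroxy-3-methoxyphenyl)propan-2-yl]oxy-3-methoxyphenyl}(hydroxy)methyl]-3-(4-hydroxy-3-methoxybenzyl)dihydrofuran-2(3H)-one (CNP0233652.1) | COc1cc(C[C@H]2C(=O)OC[C@@H]2[C@@H](O)c2ccc(O[C@@H](CO)[C@@H](O)c3ccc(O)c(OC)c3)c(OC)c2)ccc1O | target

## Step count and least certain steps

Total: 14 steps. Longest linear sequence: 10 steps (1, 3, 4, 5, 6, 8, 9, 10, 13, 14, from phenol 1).

**Step 8 (key step).** The most likely failure is slow addition to the electron-rich aldehyde, so that retro-aldol equilibration before silylation erodes anti and facial selectivity, or ring closure of the magnesium aldolate onto the methyl ester before it is silylated. The fallback replaces the auxiliary-bound metal enolate by enamine catalysis. It sets out from 14: methyl 4-oxobutanoate is added slowly in DMF at 4 °C in the presence of L-proline, which forms the enamine (S)-1-[(E)-4-methoxy-4-oxobut-1-enyl]pyrrolidine-2-carboxylic acid F1. Its anti-selective addition to 14 through the hydrogen-bonded chair (known for this donor with aromatic aldehydes) gives formyl ester 21. NaBH4 in MeOH at 0 °C in the same flask gives 22, and the route is rejoined at lactone 23, without 17 to 20. The L-enantiomer of proline is the one that leads to the (3S,4R) aldehyde; the limit of this fallback is the low electrophilicity of 14, which the slow addition of the donor is meant to offset.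

**Step 9.** The most likely failure is over-reduction (borohydride attack on the methyl ester or on the new lactone) or opening of the oxazolidinone ring by hydride at the carbamate carbonyl, since the imide carbonyl of 20 is hindered. The fallback separates cleavage and reduction. It sets out from 20: LiOH/H2O2 in THF/H2O at 0 °C cleaves the imide to (2S,3R)-3-hydroxy-2-(2-methoxy-2-oxoethyl)-3-ArB-propaneperoxoic acid F2, Na2SO3 reduces it to (2S,3R)-3-hydroxy-2-(2-methoxy-2-oxoethyl)-3-ArB-propanoic acid F3, and BH3·SMe2 in THF at 0 °C reduces the carboxylic acid beside the methyl ester to 22, which closes to 23, where the route is rejoined.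

**Step 14.** The most likely failure is slow cleavage of the hindered benzylic silyl ether on O7; the longer exposure to fluoride allows acyl migration of the lactone to the freed O7 or quinone-methide formation at C7'' once the ring C phenol is free. The fallback changes the O7 protecting group. It sets out from 23: Et3SiOTf/2,6-lutidine gives (R)-4-[(R)-ArB(triethylsilyloxy)methyl]dihydrofuran-2(3H)-one F4; LiN(SiMe3)2 gives the lithium enolate of F4, F5, which is benzylated with 26 to (3R,4R)-4-[(R)-ArB(triethylsilyloxy)methyl]-3-[3-methoxy-4-(triisopropylsilyloxy)benzyl]dihydrofuran-2(3H)-one F6. The triethylsilyl ether on O7 then leaves with the other silyl groups under shorter, colder Bu4NF/AcOH treatment, and the route is rejoined at 29.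

**Step 1.** The most likely failure is acyl transfer from the imide to the phenoxide, or C-alkylation of the product by remaining 2, since the product CH2 is more acidic than that of 2. The fallback makes the ether before the imide. It sets out from 1: chloroacetic acid and NaOH in water at reflux give (4-bromo-2-methoxyphenoxy)acetic acid F7; pivaloyl chloride/Et3N converts it into (4-bromo-2-methoxyphenoxy)acetic pivalic anhydride F8, which acylates 15 in the presence of LiCl to give 3, where the route is rejoined.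

## Further compounds

F1 | step 8 | (S)-1-[(E)-4-methoxy-4-oxobut-1-enyl]pyrrolidine-2-carboxylic acid | COC(=O)C/C=C/N1CCC[C@H]1C(=O)O
F2 | step 9 | (2S,3R)-3-hydroxy-2-(2-methoxy-2-oxoethyl)-3-ArB-propaneperoxoic acid | COC(=O)C[C@H](C(=O)OO)[C@@H](O)c1ccc(O[C@@H](CO[Si](C)(C)C(C)(C)C)[C@@H](O[Si](C)(C)C(C)(C)C)c2ccc(O[Si](C(C)C)(C(C)C)C(C)C)c(OC)c2)c(OC)c1
F3 | step 9 | (2S,3R)-3-hydroxy-2-(2-methoxy-2-oxoethyl)-3-ArB-propanoic acid | COC(=O)C[C@H](C(=O)O)[C@@H](O)c1ccc(O[C@@H](CO[Si](C)(C)C(C)(C)C)[C@@H](O[Si](C)(C)C(C)(C)C)c2ccc(O[Si](C(C)C)(C(C)C)C(C)C)c(OC)c2)c(OC)c1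
F4 | step 14 | (R)-4-[(R)-ArB(triethylsilyloxy)methyl]dihydrofuran-2(3H)-one | O=C1C[C@H](CO1)[C@@H](O[Si](CC)(CC)CC)c1ccc(O[C@@H](CO[Si](C)(C)C(C)(C)C)[C@@H](O[Si](C)(C)C(C)(C)C)c2ccc(O[Si](C(C)C)(C(C)C)C(C)C)c(OC)c2)c(OC)c1
F5 | step 14 | lithium enolate of F4 | [Li]OC1=C[C@H](CO1)[C@@H](O[Si](CC)(CC)CC)c1ccc(O[C@@H](CO[Si](C)(C)C(C)(C)C)[C@@H](O[Si](C)(C)C(C)(C)C)c2ccc(O[Si](C(C)C)(C(C)C)C(C)C)c(OC)c2)c(OC)c1
F6 | step 14 | (3R,4R)-4-[(R)-ArB(triethylsilyloxy)methyl]-3-[3-methoxy-4-(triisopropylsilyloxy)benzyl]dihydrofuran-2(3H)-one | COc1cc(C[C@H]2C(=O)OC[C@@H]2[C@@H](O[Si](CC)(CC)CC)c2ccc(O[C@@H](CO[Si](C)(C)C(C)(C)C)[C@@H](O[Si](C)(C)C(C)(C)C)c3ccc(O[Si](C(C)C)(C(C)C)C(C)C)c(OC)c3)c(OC)c2)ccc1O[Si](C(C)C)(C(C)C)C(C)C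
F7 | step 1 | (4-bromo-2-methoxyphenoxy)acetic acid | COc1cc(Br)ccc1OCC(=O)O
F8 | step 1 | (4-bromo-2-methoxyphenoxy)acetic pivalic anhydride | COc1cc(Br)ccc1OCC(=O)OC(=O)C(C)(C)C
A1 | alternative 1 | (3R,4R)-4-[(R)-(tert-butyldimethylsilyloxy)(4-hydroxy-3-methoxyphenyl)methyl]-3-[3-methoxy-4-(triisopropylsilyloxy)benzyl]dihydrofuran-2(3H)-one | COc1cc(C[C@H]2C(=O)OC[C@@H]2[C@@H](O[Si](C)(C)C(C)(C)C)c2ccc(O)c(OC)c2)ccc1O[Si](C(C)C)(C(C)C)C(C)C
A2 | alternative 1 | 2-bromo-1-[3-methoxy-4-(triisopropylsilyloxy)phenyl]ethan-1-one | COc1cc(C(=O)CBr)ccc1O[Si](C(C)C)(C(C)C)C(C)C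
A3 | alternative 1 | (3R,4R)-4-[(R)-(tert-butyldimethylsilyloxy){3-methoxy-4-[2-(3-methoxy-4-triisopropylsilyloxyphenyl)-2-oxoethoxy]phenyl}methyl]-3-[3-methoxy-4-(triisopropylsilyloxy)benzyl]dihydrofuran-2(3H)-one | COc1cc(C[C@H]2C(=O)OC[C@@H]2[C@@H](O[Si](C)(C)C(C)(C)C)c2ccc(OCC(=O)c3ccc(O[Si](C(C)C)(C(C)C)C(C)C)c(OC)c3)c(OC)c2)ccc1O[Si](C(C)C)(C(C)C)C(C)C
A4 | alternative 2 | 2-ArB-1,3-dithiane | C1CSC(SC1)c1ccc(O[C@@H](CO[Si](C)(C)C(C)(C)C)[C@@H](O[Si](C)(C)C(C)(C)C)c2ccc(O[Si](C(C)C)(C(C)C)C(C)C)c(OC)c2)c(OC)c1
A5 | alternative 2 | (3R,4R)-4-(ArB-carbonyl)-3-[3-methoxy-4-(triisopropylsilyloxy)benzyl]dihydrofuran-2(3H)-one | COc1cc(C[C@H]2C(=O)OC[C@@H]2C(=O)c2ccc(O[C@@H](CO[Si](C)(C)C(C)(C)C)[C@@H](O[Si](C)(C)C(C)(C)C)c3ccc(O[Si](C(C)C)(C(C)C)C(C)C)c(OC)c3)c(OC)c2)ccc1O[Si](C(C)C)(C(C)C)C(C)C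
A6 | alternative 3 | (R,E)-4-ArB-4-(tert-butyldimethylsilyloxy)but-2-en-1-yl 3-[3-methoxy-4-(triisopropylsilyloxy)phenyl]propanoate | O=C(CCc1ccc(O[Si](C(C)C)(C(C)C)C(C)C)c(OC)c1)OC/C=C/[C@@H](O[Si](C)(C)C(C)(C)C)c1ccc(O[C@@H](CO[Si](C)(C)C(C)(C)C)[C@@H](O[Si](C)(C)C(C)(C)C)c2ccc(O[Si](C(C)C)(C(C)C)C(C)C)c(OC)c2)c(OC)c1
A7 | alternative 3 | (2R,3S)-3-[(R)-ArB(tert-butyldimethylsilyloxy)methyl]-2-[3-methoxy-4-(triisopropylsilyloxy)benzyl]pent-4-enoic acid | COc1cc(C[C@@H](C(=O)O)[C@H](C=C)[C@@H](O[Si](C)(C)C(C)(C)C)c2ccc(O[C@@H](CO[Si](C)(C)C(C)(C)C)[C@@H](O[Si](C)(C)C(C)(C)C)c3ccc(O[Si](C(C)C)(C(C)C)C(C)C)c(OC)c3)c(OC)c2)ccc1O[Si](C(C)C)(C(C)C)C(C)C
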